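**Retrosynthetic overview**
- The 14-membered ring is closed last, at C11–C12: a chiral triazolylidene turns the C11 aldehyde of an open-chain keto-aldehyde into an acyl-anion equivalent that adds to the C12 methyl ketone, giving the tertiary α-ketol and the C12 centre in one operation.
- The C10–C11 aldehyde comes from the C9 allylic alcohol by palladium decarboxylative allylation of its vinyl carbonate; C9–OH comes from SeO2 oxidation of the prenyl end.
- The acrylate comes from a terminal alkyne by Markovnikov methoxycarbonylation, and the alkyne from an aldehyde.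
- C1 is set by an enamine-catalysed Michael addition of an epoxy-aldehyde to methyl vinyl ketone, which also brings C12–C14 and the C12 methyl group.
- The cis-oxirane (C3, C4) is made first, by Sharpless epoxidation of nerol; ring order: oxirane (step 1), carbocycle (step 9).

Assumption: atom labels follow cembrane numbering (C1 carries the acrylate, C3–C4 the oxirane, C7=C8 the alkene, C11 the ketone, C12 the carbinol; target = 1S,3R,4S,7E,12S); the triazolium antipode named in step 9 is taken to give 12S, and its commercial mirror image is used unchanged if a trial run shows the opposite sense.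

**Route**

Step 1
Reactants: 1 nerol [(2Z)-3,7-dimethylocta-2,6-dien-1-ol]
Product: 2 [(2R,3S)-3-methyl-3-(4-methylpent-3-en-1-yl)oxiran-2-yl]methanol
Conditions: Ti(OiPr)4 (5 mol%), D-(−)-diethyl tartrate (7 mol%), t-BuOOH (2 equiv, in decane), 4 Å molecular sieves, CH2Cl2, −20 °C
Reagents that add atoms: tert-butyl hydroperoxide, CC(C)(C)OO
Why: Sharpless asymmetric epoxidation: the allylic alcohol is held on the titanium tartrate dimer, which with the D-(−)-ester delivers oxygen to the face that gives the (2R,3S) cis-oxirane (mirror image of the known L-(+)-tartrate result, about 90% ee for this Z substrate), fixing C3 and C4 while the distal alkene, which has no directing hydroxyl, is left alone.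

Step 2
Reactants: 2 [(2R,3S)-3-methyl-3-(4-methylpent-3-en-1-yl)oxiran-2-yl]methanol, 3 acetaldehyde N,N-dimethylhydrazone
Product: 6 3-[(2R,3S)-3-methyl-3-(4-methylpent-3-en-1-yl)oxiran-2-yl]propanal, via epoxy triflate 4 (not isolated), via alkylated dimethylhydrazone 5 (not isolated)
Conditions: Tf2O (1.1 equiv), 2,6-lutidine, CH2Cl2, −78 °C; transfer cold into 3 (1.5 equiv)/LiN(iPr)2 (1.4 equiv), THF, −78 °C; then CuCl2, aq. phosphate buffer pH 7, THF, rt
Reagents that add atoms: trifluoromethanesulfonic anhydride, O=S(=O)(OS(=O)(=O)C(F)(F)F)C(F)(F)F (triflyl group of 4); water, O (aldehyde oxygen of 6)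
Why: The primary triflate next to the oxirane undergoes SN2 C-alkylation by the Corey–Enders lithio-hydrazone (aza-enolate alkylation) at −78 °C faster than any epoxide opening, adding C1 and C15, and CuCl2-assisted hydrolysis at pH 7 frees the aldehyde without the acid that would open a trisubstituted oxirane; no stereocentre is formed.

Step 3
Reactants: 6 3-[(2R,3S)-3-methyl-3-(4-methylpent-3-en-1-yl)oxiran-2-yl]propanal, 7 methyl vinyl ketone (but-3-en-2-one)
Product: 8 (2S)-2-{[(2R,3S)-3-methyl-3-(4-methylpent-3-en-1-yl)oxiran-2-yl]methyl}-5-oxohexanal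
Conditions: (S)-α,α-diphenylprolinol trimethylsilyl ether (10 mol%), ethyl 3,4-dihydroxybenzoate (20 mol%), 7 (1.5 equiv), CH2Cl2, 4 °C
Reagents that add atoms: none
Why: Enamine-catalysed Michael addition of an aldehyde to an enone: the E-enamine is attacked by 7 on the face away from the diphenyl(silyloxy)methyl group, which for the (S)-catalyst gives (S) at C1 (typically above 95% ee for this reaction type), independently of the remote oxirane.

Step 4
Reactants: 8 (2S)-2-{[(2R,3S)-3-methyl-3-(4-methylpent-3-en-1-yl)oxiran-2-yl]methyl}-5-oxohexanal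
Product: 9 (5S)-5-ethynyl-6-[(2R,3S)-3-methyl-3-(4-methylpent-3-en-1-yl)oxiran-2-yl]hexan-2-one
Conditions: dimethyl (1-diazo-2-oxopropyl)phosphonate, K2CO3, MeOH, 0 °C, 30 min; then 8, 0 °C → rt
Reagents that add atoms: dimethyl (1-diazo-2-oxopropyl)phosphonate, COP(=O)(OC)C(=[N+]=[N-])C(C)=O
Why: Ohira–Bestmann (Seyferth–Gilbert) homologation: the diazophosphonate anion made in the flask adds only to the aldehyde, loses dimethyl phosphate and N2, and the alkylidene carbene rearranges to the alkyne, while the ketone does not react and pre-forming the reagent keeps the α-branched aldehyde's contact with base short so that C1 is not epimerised and the intramolecular aldol is outrun.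

Step 5
Reactants: 9 (5S)-5-ethynyl-6-[(2R,3S)-3-methyl-3-(4-methylpent-3-en-1-yl)oxiran-2-yl]hexan-2-one
Product: 10 methyl (3S)-2-methylidene-3-{[(2R,3S)-3-methyl-3-(4-methylpent-3-en-1-yl)oxiran-2-yl]methyl}-6-oxoheptanoate
Conditions: Pd(OAc)2 (1 mol%), 2-(diphenylphosphino)pyridine (30 mol%), CH3SO3H (15 mol%), CO (10 bar), MeOH/CH2Cl2, 40 °C
Reagents that add atoms: carbon monoxide, [C-]#[O+]; methanol, CO
Why: Palladium-catalysed Markovnikov hydromethoxycarbonylation of a terminal alkyne (Drent-type): the pyridylphosphine relays the proton so that the ester goes onto the internal carbon (branched to linear typically above 95:5), giving the 2-substituted acrylate directly, with ligand in two-fold excess over acid so that no free strong acid meets the oxirane; C1 is untouched.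

Step 6
Reactants: 10 methyl (3S)-2-methylidene-3-{[(2R,3S)-3-methyl-3-(4-methylpent-3-en-1-yl)oxiran-2-yl]methyl}-6-oxoheptanoate
Product: 11 methyl (3S)-3-({(2R,3S)-3-[(3E)-5-hydroxy-4-methylpent-3-en-1-yl]-3-methyloxiran-2-yl}methyl)-2-methylidene-6-oxoheptanoate
Conditions: SeO2 (0.3 equiv), t-BuOOH (2.5 equiv), CH2Cl2, 0 °C → rt, stopped at about 70% conversion
Reagents that add atoms: tert-butyl hydroperoxide, CC(C)(C)OO
Why: Sharpless catalytic SeO2/t-BuOOH allylic oxidation (ene reaction then [2,3] shift) picks the (E)-methyl group of the electron-rich trisubstituted alkene and leaves the electron-poor acrylate, the ketone and the oxirane alone, giving the E allylic alcohol whose carbinol carbon becomes C9.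

Step 7
Reactants: 11 methyl (3S)-3-({(2R,3S)-3-[(3E)-5-hydroxy-4-methylpent-3-en-1-yl]-3-methyloxiran-2-yl}methyl)-2-methylidene-6-oxoheptanoate
Product: 12 methyl (3S)-3-({(2R,3S)-3-[(3E)-5-{[(ethenyloxy)carbonyl]oxy}-4-methylpent-3-en-1-yl]-3-methyloxiran-2-yl}methyl)-2-methylidene-6-oxoheptanoate
Conditions: vinyl chloroformate (1.3 equiv), pyridine, CH2Cl2, 0 °C
Reagents that add atoms: vinyl chloroformate (ethenyl carbonochloridate), C=COC(Cl)=O
Why: Plain O-acylation of the primary allylic alcohol by the chloroformate with pyridine as acid scavenger installs the allyl enol carbonate needed for the next step; no stereocentre is touched.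

Step 8
Reactants: 12 methyl (3S)-3-({(2R,3S)-3-[(3E)-5-{[(ethenyloxy)carbonyl]oxy}-4-methylpent-3-en-1-yl]-3-methyloxiran-2-yl}methyl)-2-methylidene-6-oxoheptanoate
Product: 13 methyl (3S)-3-({(2R,3S)-3-methyl-3-[(3E)-4-methyl-7-oxohept-3-en-1-yl]oxiran-2-yl}methyl)-2-methylidene-6-oxoheptanoate
Conditions: Pd(PPh3)4 (5 mol%), THF, rt
Reagents that add atoms: none
Why: Tsuji decarboxylative allylation of an allyl enol carbonate: zerovalent palladium ionises the carbonate, CO2 is lost, and the acetaldehyde enolate formed as an ion pair attacks the less hindered CH2 end of the syn π-allyl, giving the linear γ,δ-unsaturated aldehyde (C10, C11) with the E alkene kept, under neutral conditions that tolerate ketone, acrylate and oxirane.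

Step 9
Reactants: 13 methyl (3S)-3-({(2R,3S)-3-methyl-3-[(3E)-4-methyl-7-oxohept-3-en-1-yl]oxiran-2-yl}methyl)-2-methylidene-6-oxoheptanoate
Product: 14 methyl 2-[(1S,3R,4S,7E,12S)-3,4-epoxy-12-hydroxy-4,8,12-trimethyl-11-oxocyclotetradec-7-en-1-yl]prop-2-enoate (ring numbered as in cembrane; CNP0154954.4)
Conditions: (5aS,10bR)-2-(pentafluorophenyl)-5a,10b-dihydro-4H,6H-indeno[2,1-b][1,2,4]triazolo[4,3-d][1,4]oxazin-2-ium tetrafluoroborate (20 mol%), iPr2NEt (20 mol%), toluene, 40 °C, 13 added by syringe pump over 24 h to 1 mM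
Reagents that add atoms: none
Why: Proposed new method: the triazolylidene adds to the C11 aldehyde and proton transfer gives the Breslow intermediate, an acyl-anion equivalent, whose carbon attacks the C12 methyl ketone through a hydrogen-bonded five-membered transition state in which the aminoindanol backbone selects one ketone face (taken to give 12S), and loss of the carbene leaves the tertiary α-ketol and the 14-membered ring; the closest known reactions are the enantioselective intramolecular crossed aldehyde–ketone benzoin cyclisations to five- and six-membered rings with this catalyst class and carbene-catalysed macrocyclisations, and slow addition at high dilution is relied on to favour ring closure over the reversible aldehyde self-benzoin, while the 2-alkyl acrylate is a poor Stetter acceptor.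

**Compound list**

1 | nerol, (2Z)-3,7-dimethylocta-2,6-dien-1-ol | CC(C)=CCC/C(C)=C\CO | starting material
2 | [(2R,3S)-3-methyl-3-(4-methylpent-3-en-1-yl)oxiran-2-yl]methanol | CC(C)=CCC[C@]1(C)O[C@@H]1CO | intermediate
3 | acetaldehyde N,N-dimethylhydrazone | C/C=N/N(C)C | starting material
4 | [(2R,3S)-3-methyl-3-(4-methylpent-3-en-1-yl)oxiran-2-yl]methyl trifluoromethanesulfonate | CC(C)=CCC[C@]1(C)O[C@@H]1COS(=O)(=O)C(F)(F)F | intermediate
5 | 1,1-dimethyl-2-{(E)-3-[(2R,3S)-3-methyl-3-(4-methylpent-3-en-1-yl)oxiran-2-yl]propylidene}hydrazine | CC(C)=CCC[C@]1(C)O[C@@H]1CC/C=N/N(C)C | intermediate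
6 | 3-[(2R,3S)-3-methyl-3-(4-methylpent-3-en-1-yl)oxiran-2-yl]propanal | CC(C)=CCC[C@]1(C)O[C@@H]1CCC=O | intermediate
7 | methyl vinyl ketone, but-3-en-2-one | C=CC(C)=O | starting material
8 | (2S)-2-{[(2R,3S)-3-methyl-3-(4-methylpent-3-en-1-yl)oxiran-2-yl]methyl}-5-oxohexanal | CC(C)=CCC[C@]1(C)O[C@@H]1C[C@H](CCC(C)=O)C=O | intermediate
9 | (5S)-5-ethynyl-6-[(2R,3S)-3-methyl-3-(4-methylpent-3-en-1-yl)oxiran-2-yl]hexan-2-one | CC(C)=CCC[C@]1(C)O[C@@H]1C[C@H](CCC(C)=O)C#C | intermediate
10 | methyl (3S)-2-methylidene-3-{[(2R,3S)-3-methyl-3-(4-methylpent-3-en-1-yl)oxiran-2-yl]methyl}-6-oxoheptanoate | CC(C)=CCC[C@]1(C)O[C@@H]1C[C@H](CCC(C)=O)C(=C)C(=O)OC | intermediate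
11 | methyl (3S)-3-({(2R,3S)-3-[(3E)-5-hydroxy-4-methylpent-3-en-1-yl]-3-methyloxiran-2-yl}methyl)-2-methylidene-6-oxoheptanoate | OC/C(C)=C/CC[C@]1(C)O[C@@H]1C[C@H](CCC(C)=O)C(=C)C(=O)OC | intermediate
12 | methyl (3S)-3-({(2R,3S)-3-[(3E)-5-{[(ethenyloxy)carbonyl]oxy}-4-methylpent-3-en-1-yl]-3-methyloxiran-2-yl}methyl)-2-methylidene-6-oxoheptanoate | C=COC(=O)OC/C(C)=C/CC[C@]1(C)O[C@@H]1C[C@H](CCC(C)=O)C(=C)C(=O)OC | intermediate
13 | methyl (3S)-3-({(2R,3S)-3-methyl-3-[(3E)-4-methyl-7-oxohept-3-en-1-yl]oxiran-2-yl}methyl)-2-methylidene-6-oxoheptanoate | O=CCC/C(C)=C/CC[C@]1(C)O[C@@H]1C[C@H](CCC(C)=O)C(=C)C(=O)OC | intermediate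
14 | methyl 2-[(1S,3R,4S,7E,12S)-3,4-epoxy-12-hydroxy-4,8,12-trimethyl-11-oxocyclotetradec-7-en-1-yl]prop-2-enoate (cembrane ring numbering) | C=C(C(=O)OC)[C@H]1CC[C@](C)(O)C(=O)CC/C(C)=C/CC[C@]2(C)O[C@@H]2C1 | target

**Totals**

Total step count: 9. Longest linear sequence: 9 steps (1 → 14).

**Steps most likely to fail, with fallbacks**

Step 9 (ring closure). This is the least certain step: at any practical concentration the aldehyde self-benzoin competes with capture by an unactivated ketone across a 14-membered ring, the equilibrium may be unfavourable, and the sense of induction at C12 is unproven. The fallback sets out from alkyne 9 and comes back at target 14. Divalent samarium would reduce the acrylate, so the ring is closed before the ester is made. SeO2/t-BuOOH on 9 gives the ethynyl allylic alcohol F1, vinyl chloroformate and pyridine give its vinyl carbonate F2, and Pd(PPh3)4 gives the ethynyl keto-aldehyde F3 (the chemistry of steps 6 to 8). SmI2 (THF, −78 °C to rt, 1 mM) then closes the ring by ketyl–carbonyl pinacol coupling to the macrocyclic 11,12-diol F4. Dess–Martin periodinane oxidises only its secondary C11 hydroxyl to the ethynyl α-ketol F5. The pinacol step gives no reagent control at C12, so the 12S and 12R isomers are separated here. The methoxycarbonylation of step 5 then turns F5 into 14.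

Step 8 (decarboxylative allylation). The unsubstituted acetaldehyde enolate may over-allylate, undergo aldol reaction, or add to the acrylate. The fallback sets out from 11 and comes back at 13. MnO2 oxidises 11 to the enal F8. (Triphenylphosphoranylidene)acetaldehyde in toluene at 80 °C extends it to the dienal F9. Transfer hydrogenation with a Hantzsch ester and dibenzylammonium trifluoroacetate (THF, rt) reduces only the aldehyde-conjugated C9=C10 bond and gives 13; 1,6-reduction is the selectivity to watch.

Step 5 (alkyne to acrylate). The acid co-catalyst may open the trisubstituted oxirane by methanolysis. The fallback sets out from 9 and comes back at 10, with no acid anywhere. Mo(CO)3(CNtBu)3-catalysed hydrostannation with Bu3SnH (THF, 55 °C) places tin on the internal carbon and gives the 2-stannyl alkene F6. Iodine in CH2Cl2 at 0 °C converts it into the 2-iodo alkene F7. Pd(PPh3)4, CO (1 atm), MeOH and Et3N at 50 °C then give 10.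

**Further compounds**

F1 | step 9 | (5S)-5-ethynyl-6-{(2R,3S)-3-[(3E)-5-hydroxy-4-methylpent-3-en-1-yl]-3-methyloxiran-2-yl}hexan-2-one | OC/C(C)=C/CC[C@]1(C)O[C@@H]1C[C@H](CCC(C)=O)C#C
F2 | step 9 | ethenyl carbonate of F1 (O-[(ethenyloxy)carbonyl] derivative of its allylic hydroxyl) | C=COC(=O)OC/C(C)=C/CC[C@]1(C)O[C@@H]1C[C@H](CCC(C)=O)C#C
F3 | step 9 | ethynyl keto-aldehyde (13 with ethynyl in place of the 1-(methoxycarbonyl)ethenyl group) | O=CCC/C(C)=C/CC[C@]1(C)O[C@@H]1C[C@H](CCC(C)=O)C#C
F4 | step 9 | (1S,3R,4S,7E,12S)-3,4-epoxy-1-ethynyl-4,8,12-trimethylcyclotetradec-7-ene-11,12-diol, both C11 epimers (cembrane ring numbering) | C#C[C@H]1CC[C@](C)(O)C(O)CC/C(C)=C/CC[C@]2(C)O[C@@H]2C1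
F5 | step 9 | (1S,3R,4S,7E,12S)-3,4-epoxy-1-ethynyl-12-hydroxy-4,8,12-trimethylcyclotetradec-7-en-11-one (cembrane ring numbering) | C#C[C@H]1CC[C@](C)(O)C(=O)CC/C(C)=C/CC[C@]2(C)O[C@@H]2C1
F6 | step 5 | (5S)-6-[(2R,3S)-3-methyl-3-(4-methylpent-3-en-1-yl)oxiran-2-yl]-5-[1-(tributylstannyl)ethenyl]hexan-2-one | CC(C)=CCC[C@]1(C)O[C@@H]1C[C@H](CCC(C)=O)C(=C)[Sn](CCCC)(CCCC)CCCC
F7 | step 5 | (5S)-5-(1-iodoethenyl)-6-[(2R,3S)-3-methyl-3-(4-methylpent-3-en-1-yl)oxiran-2-yl]hexan-2-one | CC(C)=CCC[C@]1(C)O[C@@H]1C[C@H](CCC(C)=O)C(=C)I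
F8 | step 8 | methyl (3S)-3-({(2R,3S)-3-methyl-3-[(3E)-4-methyl-5-oxopent-3-en-1-yl]oxiran-2-yl}methyl)-2-methylidene-6-oxoheptanoate | O=C/C(C)=C/CC[C@]1(C)O[C@@H]1C[C@H](CCC(C)=O)C(=C)C(=O)OC
F9 | step 8 | methyl (3S)-3-({(2R,3S)-3-methyl-3-[(3E,5E)-4-methyl-7-oxohepta-3,5-dien-1-yl]oxiran-2-yl}methyl)-2-methylidene-6-oxoheptanoate | O=C/C=C/C(C)=C/CC[C@]1(C)O[C@@H]1C[C@H](CCC(C)=O)C(=C)C(=O)OC
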